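**Plan**

- Numbering follows the benzofuran skeleton of the target (O1, C2, C3, C3a, C4–C7, C7a). Ring A is the carbocycle C3a–C7a, ring B the dihydrofuran.
- Retrosynthesis: remove the side-chain silyl ether, cut the C3a–OH bond and then the C5–prenyl bond, which rearomatises ring A. Then cut ring B at C3a–C3 and at O1–C7a.
- Enabling feature: with ring A aromatic, ring B is a 2-substituted 2,3-dihydrobenzofuran. C7a and C3a are the ipso and ortho carbons of an aryl iodide, and O1–C2–C3 plus the carbinol carbon are a terminal epoxide.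
- Forward: the aryl iodide (ring A) and the resolved epoxide are made separately and ring B closes in one palladium/norbornene step. Ring A is then dearomatised at C5 (prenylation) and at C3a (hydroxylation), and desilylation ends the route.
- Stereochemistry: C2 comes from the kinetically resolved epoxide, whose C–O bond is never broken. C5 is set by a chiral palladium catalyst, and C3a by attack anti to the C2 side chain.

Key step: step 6

Assumption: which antipode of the bisphosphine in step 9 favours 5S cannot be assigned in advance; the (R,R) ligand is written, and its enantiomer would be used if the C5 epimer predominated.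

**Route**

Step 1
Reactants: 1 2,6-dimethoxytoluene; 2 bis(pinacolato)diboron
Product: 4 5-iodo-1,3-dimethoxy-2-methylbenzene, via arylboronate 3 (not isolated)
Conditions: [Ir(cod)OMe]2 (1.5 mol%), 4,4′-di-tert-butyl-2,2′-bipyridine (3 mol%), THF, 80 °C; then CuI (10 mol%), 1,10-phenanthroline (20 mol%), KI, MeOH/H2O, air, 80 °C
Reagents that add atoms: potassium iodide, [K+].[I-]
Why: Iridium-catalysed C–H borylation is sterically governed and should take only the C–H para to the methyl group, the one position without an ortho substituent, and copper-catalysed iododeboronation then places iodine meta to both methoxy groups, where electrophilic iodination cannot reach.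

Step 2
Reactants: 4 5-iodo-1,3-dimethoxy-2-methylbenzene; 5 isobutyryl chloride
Product: 6 1-(6-iodo-2,4-dimethoxy-3-methylphenyl)-2-methylpropan-1-one
Conditions: AlCl3 (1.2 equiv), CH2Cl2, −10 to 0 °C
Reagents that add atoms: none
Why: Friedel–Crafts acylation, in which the two free ring positions are equivalent by symmetry (each ortho to one methoxy group and para to the other) so that one ketone should form, while the iodine, meta to both donors, is not activated towards acid-induced loss.

Step 3
Reactants: 7 2-methylbut-3-en-2-ol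
Product: 8 rac-2-(oxiran-2-yl)propan-2-ol
Conditions: mCPBA, CH2Cl2, 0 °C to rt
Reagents that add atoms: 3-chloroperbenzoic acid, OOC(=O)c1cccc(Cl)c1
Why: Prilezhaev epoxidation of the vinyl group, helped by hydrogen bonding of the allylic hydroxyl to the peracid, gives the racemic epoxy alcohol.

Step 4
Reactants: 8 rac-2-(oxiran-2-yl)propan-2-ol
Product: 9 rac-triethyl{[2-(oxiran-2-yl)propan-2-yl]oxy}silane
Conditions: TESOTf, 2,6-lutidine, CH2Cl2, −78 °C
Reagents that add atoms: triethylsilyl trifluoromethanesulfonate, CC[Si](CC)(CC)OS(=O)(=O)C(F)(F)F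
Why: Silylation of the hindered tertiary alcohol with a silyl triflate and a hindered base at low temperature, which removes the free alkoxide that would otherwise allow Payne rearrangement under the basic conditions of step 6.

Step 5
Reactants: 9 rac-triethyl{[2-(oxiran-2-yl)propan-2-yl]oxy}silane
Product: 10 (S)-triethyl{[2-(oxiran-2-yl)propan-2-yl]oxy}silane
Conditions: (R,R)-(salen)Co(OAc) (2 mol%; salen = N,N′-bis(3,5-di-tert-butylsalicylidene)cyclohexane-1,2-diamine dianion), H2O (0.55 equiv), THF, 0 °C to rt
Reagents that add atoms: none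
Why: Jacobsen hydrolytic kinetic resolution, in which the (R,R)-cobalt salen catalyst should hydrolyse the (R)-epoxide at its CH2 terminus and leave the (S)-epoxide, whose ring CH becomes C2 of the target.

Step 6
Reactants: 6 1-(6-iodo-2,4-dimethoxy-3-methylphenyl)-2-methylpropan-1-one; 10 (S)-triethyl{[2-(oxiran-2-yl)propan-2-yl]oxy}silane
Product: 11 1-[(2S)-4,6-dimethoxy-5-methyl-2-{2-[(triethylsilyl)oxy]propan-2-yl}-2,3-dihydro-1-benzofuran-7-yl]-2-methylpropan-1-one
Conditions: Pd(OAc)2 (10 mol%), XPhos (20 mol%), potassium bicyclo[2.2.1]hept-5-ene-2-carboxylate (50 mol%), Cs2CO3 (1.5 equiv), 10 (2 equiv), NMP, 80 °C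
Reagents that add atoms: none
Why: Catellani-type relay: the C7a–I bond adds oxidatively to zerovalent palladium, the norbornene inserts and base-assisted palladation of the only ortho C–H (C3a) gives an aryl–norbornyl palladacycle of divalent palladium, which opens epoxide 10 at its CH2 terminus to form C3a–C3, after which the norbornene is extruded and the tethered alkoxide forms O1–C7a by C–O reductive elimination. The closest known reaction type is the palladium/norbornene annulation of ortho-substituted aryl iodides with terminal epoxides to 2-substituted 2,3-dihydrobenzofurans. Ring B closes in a 5-exo sense, the alkoxide oxygen attacking the palladium-bearing C7a within a six-membered oxapalladacycle. No stereocentre is created: C2 is the ring CH of the epoxide, its C–O bond is never broken, and the S configuration is carried over unchanged. The step needs a single alkylation at C3a, attack at the epoxide CH2 and O-arylation at C7a only: the isobutyryl group blocks the second ortho position and forces norbornene extrusion after one alkylation, the silyloxyisopropyl group screens the epoxide CH, and the site of the iodine, not a choice between phenolic oxygens, decides which carbon receives O1. The C–H to be palladated lies beside a methoxy group, at the hindered end of the known scope, which is why a bulky electron-rich biarylphosphine and an excess of the epoxide are specified.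

Step 7
Reactants: 11 1-[(2S)-4,6-dimethoxy-5-methyl-2-{2-[(triethylsilyl)oxy]propan-2-yl}-2,3-dihydro-1-benzofuran-7-yl]-2-methylpropan-1-one
Product: 12 1-[(2S)-4,6-dihydroxy-5-methyl-2-{2-[(triethylsilyl)oxy]propan-2-yl}-2,3-dihydro-1-benzofuran-7-yl]-2-methylpropan-1-one
Conditions: NaSEt (8 equiv), DMF, 130 °C; then aq. NH4Cl
Reagents that add atoms: none
Why: Nucleophilic (SN2) demethylation by thiolate, in which both methyl ethers are ortho or para to the ketone so that each phenoxide is a stabilised leaving group, while the secondary ring ether, the tertiary silyl ether and the ketone should not be attacked.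

Step 8
Reactants: 13 3-methylbut-2-en-1-ol
Product: 14 methyl 3-methylbut-2-en-1-yl carbonate
Conditions: ClCO2Me, pyridine, CH2Cl2, 0 °C
Reagents that add atoms: methyl chloroformate, COC(Cl)=O
Why: O-Acylation of the primary allylic alcohol with a chloroformate gives the allylic carbonate that ionises to a pi-allyl complex and releases its own base.

Step 9
Reactants: 12 1-[(2S)-4,6-dihydroxy-5-methyl-2-{2-[(triethylsilyl)oxy]propan-2-yl}-2,3-dihydro-1-benzofuran-7-yl]-2-methylpropan-1-one; 14 methyl 3-methylbut-2-en-1-yl carbonate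
Product: 15 (2S,5S)-6-hydroxy-5-methyl-5-(3-methylbut-2-en-1-yl)-7-(2-methylpropanoyl)-2-{2-[(triethylsilyl)oxy]propan-2-yl}-2,3-dihydro-1-benzofuran-4(5H)-one
Conditions: Pd2(dba)3·CHCl3 (2.5 mol%), N,N′-[(1R,2R)-cyclohexane-1,2-diyl]bis[2-(diphenylphosphanyl)benzamide] (7.5 mol%), THF, 0 °C to rt
Reagents that add atoms: none
Why: Dearomative Tsuji–Trost prenylation (asymmetric allylic alkylation) of an acylphloroglucinol-type phenoxide, in which the methoxide set free on ionisation deprotonates 12, O-prenyl ethers re-ionise under the catalyst, the carbon nucleophile attacks the unsubstituted allyl terminus through C5 (the carbon flanked by both phenoxide oxygens), and the chiral ligand pocket rather than the remote C2 centre selects the face of C5, any C5 epimer being a diastereomer removable by chromatography.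

Step 10
Reactants: 15 (2S,5S)-6-hydroxy-5-methyl-5-(3-methylbut-2-en-1-yl)-7-(2-methylpropanoyl)-2-{2-[(triethylsilyl)oxy]propan-2-yl}-2,3-dihydro-1-benzofuran-4(5H)-one
Product: 16 (2S,3aR,5S)-3a-hydroxy-5-methyl-5-(3-methylbut-2-en-1-yl)-7-(2-methylpropanoyl)-2-{2-[(triethylsilyl)oxy]propan-2-yl}-3,3a-dihydro-1-benzofuran-4,6(2H,5H)-dione
Conditions: KN(SiMe3)2 (1.1 equiv), THF, −78 °C; then 2-(benzenesulfonyl)-3-phenyloxaziridine, −78 to −20 °C; aq. NH4Cl
Reagents that add atoms: 2-(benzenesulfonyl)-3-phenyloxaziridine, O=S(=O)(c1ccccc1)N1OC1c1ccccc1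
Why: Davis oxidation of the potassium enolate, which should react at C3a because C5 is quaternary and C7 carries the acyl group, with oxygen delivered to the face opposite the bulky silyloxyisopropyl group at C2 on the adjoining five-membered ring (setting 3aR), while the sulfonyloxaziridine leaves the prenyl alkene untouched.

Step 11
Reactants: 16 (2S,3aR,5S)-3a-hydroxy-5-methyl-5-(3-methylbut-2-en-1-yl)-7-(2-methylpropanoyl)-2-{2-[(triethylsilyl)oxy]propan-2-yl}-3,3a-dihydro-1-benzofuran-4,6(2H,5H)-dione
Product: 17 (2S,3aR,5S)-3a-hydroxy-2-(2-hydroxypropan-2-yl)-5-methyl-5-(3-methylbut-2-en-1-yl)-7-(2-methylpropanoyl)-3,3a-dihydro-1-benzofuran-4,6(2H,5H)-dione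
Conditions: HF·pyridine, pyridine/THF, 0 °C to rt
Reagents that add atoms: none
Why: Fluoride-mediated cleavage of the triethylsilyl ether under buffered conditions should free the tertiary alcohol without disturbing the alpha-ketol, the vinylogous ester or the three stereocentres.

**Compound list**

1 | 2,6-dimethoxytoluene (1,3-dimethoxy-2-methylbenzene) | COc1cccc(OC)c1C | starting material
2 | bis(pinacolato)diboron | CC1(C)OB(OC1(C)C)B1OC(C)(C)C(C)(C)O1 | starting material
3 | 2-(3,5-dimethoxy-4-methylphenyl)-4,4,5,5-tetramethyl-1,3,2-dioxaborolane | COc1cc(cc(OC)c1C)B1OC(C)(C)C(C)(C)O1 | intermediate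
4 | 5-iodo-1,3-dimethoxy-2-methylbenzene | COc1cc(I)cc(OC)c1C | intermediate
5 | isobutyryl chloride (2-methylpropanoyl chloride) | CC(C)C(Cl)=O | starting material
6 | 1-(6-iodo-2,4-dimethoxy-3-methylphenyl)-2-methylpropan-1-one | CC(C)C(=O)c1c(I)cc(OC)c(C)c1OC | intermediate
7 | 2-methylbut-3-en-2-ol | CC(C)(O)C=C | starting material
8 | rac-2-(oxiran-2-yl)propan-2-ol | CC(C)(O)C1CO1 | intermediate
9 | rac-triethyl{[2-(oxiran-2-yl)propan-2-yl]oxy}silane | CC[Si](CC)(CC)OC(C)(C)C1CO1 | intermediate
10 | (S)-triethyl{[2-(oxiran-2-yl)propan-2-yl]oxy}silane | CC[Si](CC)(CC)OC(C)(C)[C@@H]1CO1 | intermediate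
11 | 1-[(2S)-4,6-dimethoxy-5-methyl-2-{2-[(triethylsilyl)oxy]propan-2-yl}-2,3-dihydro-1-benzofuran-7-yl]-2-methylpropan-1-one | CC(C)C(=O)c1c(OC)c(C)c(OC)c2C[C@@H](C(C)(C)O[Si](CC)(CC)CC)Oc12 | intermediate
12 | 1-[(2S)-4,6-dihydroxy-5-methyl-2-{2-[(triethylsilyl)oxy]propan-2-yl}-2,3-dihydro-1-benzofuran-7-yl]-2-methylpropan-1-one | CC(C)C(=O)c1c(O)c(C)c(O)c2C[C@@H](C(C)(C)O[Si](CC)(CC)CC)Oc12 | intermediate
13 | 3-methylbut-2-en-1-ol | CC(C)=CCO | starting material
14 | methyl 3-methylbut-2-en-1-yl carbonate | COC(=O)OCC=C(C)C | intermediate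
15 | (2S,5S)-6-hydroxy-5-methyl-5-(3-methylbut-2-en-1-yl)-7-(2-methylpropanoyl)-2-{2-[(triethylsilyl)oxy]propan-2-yl}-2,3-dihydro-1-benzofuran-4(5H)-one (one enol tautomer drawn) | CC(C)=CC[C@@]1(C)C(O)=C(C(=O)C(C)C)C2=C(C[C@@H](C(C)(C)O[Si](CC)(CC)CC)O2)C1=O | intermediate
16 | (2S,3aR,5S)-3a-hydroxy-5-methyl-5-(3-methylbut-2-en-1-yl)-7-(2-methylpropanoyl)-2-{2-[(triethylsilyl)oxy]propan-2-yl}-3,3a-dihydro-1-benzofuran-4,6(2H,5H)-dione | CC(C)=CC[C@@]1(C)C(=O)C(C(=O)C(C)C)=C2O[C@H](C(C)(C)O[Si](CC)(CC)CC)C[C@]2(O)C1=O | intermediate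
17 | (2S,3aR,5S)-3a-hydroxy-2-(2-hydroxypropan-2-yl)-5-methyl-5-(3-methylbut-2-en-1-yl)-7-(2-methylpropanoyl)-3,3a-dihydro-1-benzofuran-4,6(2H,5H)-dione | CC(C)=CC[C@@]1(C)C(=O)C(C(=O)C(C)C)=C2O[C@H](C(C)(C)O)C[C@]2(O)C1=O | target

**Step count and risks**

Total steps: 11. Longest linear sequence: 8 steps (steps 3, 4, 5, 6, 7, 9, 10, 11, from 7).

Steps most likely to fail:

1. Step 6. Palladation of the C–H beside the methoxy group may be too slow, so that the aryl–palladium intermediate is diverted into reduction or norbornene-containing by-products. The fallback leaves the route at 6 and rejoins it at 11, closing ring B from a phenol instead.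
   - Copper-catalysed hydroxylation of 6 (CuI, 1,10-phenanthroline, KOH, DMSO/H2O, 100 °C) would give 1-(6-hydroxy-2,4-dimethoxy-3-methylphenyl)-2-methylpropan-1-one F1.
   - Friedel–Crafts prenylation of its only free ring position with alcohol 7 and BF3·OEt2 in dioxane would give 1-[6-hydroxy-2,4-dimethoxy-3-methyl-5-(3-methylbut-2-en-1-yl)phenyl]-2-methylpropan-1-one F2.
   - Shi epoxidation (D-fructose-derived ketone, KHSO5, K2CO3, MeCN/H2O, 0 °C) would give 1-(5-{[(2R)-3,3-dimethyloxiran-2-yl]methyl}-6-hydroxy-2,4-dimethoxy-3-methylphenyl)-2-methylpropan-1-one F3.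
   - K2CO3 in methanol should then close the ring 5-exo with inversion at the epoxide CH to give 1-[(2S)-2-(2-hydroxypropan-2-yl)-4,6-dimethoxy-5-methyl-2,3-dihydro-1-benzofuran-7-yl]-2-methylpropan-1-one F4.
   - Silylation with TESOTf and 2,6-lutidine returns to 11.

2. Step 9. The phenoxide may react through C3a or oxygen instead of C5, at the substituted allyl terminus, or with poor facial discrimination at C5. The fallback leaves the route at 12 and rejoins it at 15, building the prenyl group in two stages.
   - Asymmetric dearomative allylation of 12 with allyl methyl carbonate under the Pd2(dba)3/bisphosphine system of step 9 would give (2S,5S)-6-hydroxy-5-methyl-7-(2-methylpropanoyl)-5-(prop-2-en-1-yl)-2-{2-[(triethylsilyl)oxy]propan-2-yl}-2,3-dihydro-1-benzofuran-4(5H)-one F5. Allyl carbonate is the electrophile for which this alkylation is best established, and it has no linear/branched question.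
   - Cross-metathesis with 2-methylbut-2-ene (second-generation Grubbs catalyst (H2IMes)(PCy3)Cl2Ru=CHPh, CH2Cl2, 40 °C) would turn the allyl group into the prenyl group of 15.
   - This does not cure attack at C3a; that is addressed by the sequence under point 3, where C5 is the only carbon nucleophile left.

3. Step 10. Oxygen transfer may show poor facial selectivity, because the C5 prenyl group lies on the face that must be attacked while only the C2 side chain shields the other, and the stabilised enolate may react sluggishly. The fallback leaves the route at 11 and rejoins it at 16, oxidising C3a before C5 becomes quaternary.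
   - BCl3 (CH2Cl2, −78 °C) should cleave only the methyl ether chelated to the ketone, giving 1-[(2S)-6-hydroxy-4-methoxy-5-methyl-2-{2-[(triethylsilyl)oxy]propan-2-yl}-2,3-dihydro-1-benzofuran-7-yl]-2-methylpropan-1-one F6.
   - PhI(OAc)2 in MeCN/H2O at 0 °C would add water para to the phenol oxygen, at C3a and anti to the C2 side chain, giving the para-quinol (2S,3aS)-3a-hydroxy-4-methoxy-5-methyl-7-(2-methylpropanoyl)-2-{2-[(triethylsilyl)oxy]propan-2-yl}-3,3a-dihydro-1-benzofuran-6(2H)-one F7. The descriptor is 3aS only because the priorities change; the spatial arrangement is that of the target.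
   - LiI in 2,6-lutidine would demethylate the vinylogous ester to (2S,3aR)-3a,6-dihydroxy-5-methyl-7-(2-methylpropanoyl)-2-{2-[(triethylsilyl)oxy]propan-2-yl}-3,3a-dihydro-1-benzofuran-4(2H)-one F8.
   - Prenylation of its diketone enolate with 14 under the conditions of step 9 (using bisphosphine of whichever hand is appropriate for 5S on this substrate), now possible only at C5, returns to 16.

Further compounds
F1 | step 6 | 1-(6-hydroxy-2,4-dimethoxy-3-methylphenyl)-2-methylpropan-1-one | CC(C)C(=O)c1c(O)cc(OC)c(C)c1OC
F2 | step 6 | 1-[6-hydroxy-2,4-dimethoxy-3-methyl-5-(3-methylbut-2-en-1-yl)phenyl]-2-methylpropan-1-one | CC(C)C(=O)c1c(O)c(CC=C(C)C)c(OC)c(C)c1OC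
F3 | step 6 | 1-(5-{[(2R)-3,3-dimethyloxiran-2-yl]methyl}-6-hydroxy-2,4-dimethoxy-3-methylphenyl)-2-methylpropan-1-one | CC(C)C(=O)c1c(O)c(C[C@H]2OC2(C)C)c(OC)c(C)c1OC
F4 | step 6 | 1-[(2S)-2-(2-hydroxypropan-2-yl)-4,6-dimethoxy-5-methyl-2,3-dihydro-1-benzofuran-7-yl]-2-methylpropan-1-one | CC(C)C(=O)c1c(OC)c(C)c(OC)c2C[C@@H](C(C)(C)O)Oc12
F5 | step 9 | (2S,5S)-6-hydroxy-5-methyl-7-(2-methylpropanoyl)-5-(prop-2-en-1-yl)-2-{2-[(triethylsilyl)oxy]propan-2-yl}-2,3-dihydro-1-benzofuran-4(5H)-one | C=CC[C@@]1(C)C(O)=C(C(=O)C(C)C)C2=C(C[C@@H](C(C)(C)O[Si](CC)(CC)CC)O2)C1=O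
F6 | step 10 | 1-[(2S)-6-hydroxy-4-methoxy-5-methyl-2-{2-[(triethylsilyl)oxy]propan-2-yl}-2,3-dihydro-1-benzofuran-7-yl]-2-methylpropan-1-one | CC(C)C(=O)c1c(O)c(C)c(OC)c2C[C@@H](C(C)(C)O[Si](CC)(CC)CC)Oc12
F7 | step 10 | (2S,3aS)-3a-hydroxy-4-methoxy-5-methyl-7-(2-methylpropanoyl)-2-{2-[(triethylsilyl)oxy]propan-2-yl}-3,3a-dihydro-1-benzofuran-6(2H)-one | CC(C)C(=O)C1=C2O[C@H](C(C)(C)O[Si](CC)(CC)CC)C[C@]2(O)C(OC)=C(C)C1=O
F8 | step 10 | (2S,3aR)-3a,6-dihydroxy-5-methyl-7-(2-methylpropanoyl)-2-{2-[(triethylsilyl)oxy]propan-2-yl}-3,3a-dihydro-1-benzofuran-4(2H)-one | CC(C)C(=O)C1=C2O[C@H](C(C)(C)O[Si](CC)(CC)CC)C[C@]2(O)C(=O)C(C)=C1O
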